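## Retrosynthetic overview

1. The last two steps, acetonide hydrolysis and hydrogenolysis of three benzyl ethers, release the target from a protected (2S)-flavanone.
2. Ring C is cut at C3–C4. The flavanone is the hydroacylation adduct of an ortho-formyl aryl 1-arylvinyl ether, so one enantioselective rhodium-catalysed intramolecular alkene hydroacylation forms C3–C4, closes ring C, delivers the C4 ketone and sets C2.
3. Enabling feature: in ring C, O1 joins C8a of ring A to C2, C2 carries only ring B and one H, C3 is a bare CH2, and the C4 carbonyl sits on C4a, ortho to O1 and next to O5. At the enol ether level C2=C3 is therefore a 1,1-disubstituted alkene without allylic H, and its CH2 end lies within reach of a formyl group flanked by two ether oxygens.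
4. The enol ether comes from methylenation of the aryl ester made from a ring A bromophenol and a ring B benzoic acid. The formyl group comes from the bromide by Br/Li exchange and DMF.
5. The side chain is built on ring B first: an Evans syn aldol of the ring B aryloxyacetyl imide with O-benzylvanillin fixes C8'', and a Mitsunobu inversion at C7'' gives erythro. Ring order: temporary 1,3-dioxane, then ring C; rings A, B and the guaiacyl ring are bought.

Key step: step 13

Assumption: one of the two antipodes of DTBM-SEGPHOS is taken, by analogy with the carbocyclic hydroacylations, to deliver hydride to the face of C2 that gives 2S. The sense would be checked on a model substrate. Side-chain carbons are numbered 7'', 8'', 9''; flavanone atoms carry the usual numbers.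

## Route

Step 1
Reactants: 1 methyl syringate (methyl 4-hydroxy-3,5-dimethoxybenzoate); 2 bromoacetic acid
Product: 3 2-[2,6-dimethoxy-4-(methoxycarbonyl)phenoxy]acetic acid
Conditions: NaH (2.2 equiv), THF, 0 °C to reflux; then 1 M HCl
Reagents that add atoms: none
Why: Williamson ether synthesis: the sodium phenoxide of 1 should displace bromide from sodium bromoacetate by SN2, and the water-free base leaves the methyl ester intact.

Step 2
Reactants: 3 2-[2,6-dimethoxy-4-(methoxycarbonyl)phenoxy]acetic acid; 4 (R)-4-benzyl-1,3-oxazolidin-2-one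
Product: 6 (4R)-4-benzyl-3-{[2,6-dimethoxy-4-(methoxycarbonyl)phenoxy]acetyl}-1,3-oxazolidin-2-one, via mixed pivalic anhydride 5 (not isolated)
Conditions: t-BuCOCl, Et3N, THF, −20 °C; then LiCl, 4, −20 °C to rt
Reagents that add atoms: pivaloyl chloride CC(C)(C)C(=O)Cl (its acyl group stays only in 5)
Why: N-acylation of an oxazolidinone through a mixed anhydride: the LiCl-activated auxiliary should attack the unhindered aryloxyacetyl carbonyl of 5 and not the pivaloyl carbonyl.

Step 3
Reactants: 6 aryloxyacetyl imide; 7 4-(benzyloxy)-3-methoxybenzaldehyde (O-benzylvanillin)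
Product: 10 methyl 4-{[(1S,2R)-1-(4-benzyloxy-3-methoxyphenyl)-3-[(4R)-4-benzyl-2-oxo-1,3-oxazolidin-3-yl]-1-hydroxy-3-oxopropan-2-yl]oxy}-3,5-dimethoxybenzoate (syn aldol adduct), via boron enolate 8 (not isolated), via boron aldolate 9 (not isolated)
Conditions: Bu2BOTf, i-Pr2NEt, CH2Cl2, 0 °C; 7, −78 to 0 °C; pH 7 buffer, MeOH, 30% H2O2
Reagents that add atoms: dibutylboron triflate CCCCB(CCCC)OS(=O)(=O)C(F)(F)F (its Bu2B group stays only in 8 and 9)
Why: Evans syn aldol reaction: the (Z)-boron enolate 8 should add to 7 through a chair-like Zimmerman–Traxler transition state on the enolate face turned away from the benzyl group of the (R)-auxiliary, which sets C8'' in its final spatial arrangement and C7'' as the 7''S epimer (threo), as is known for aryloxyacetyl imides in beta-O-4 lignin models.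

Step 4
Reactants: 10 syn aldol adduct
Product: 11 methyl 4-{[(1S,2S)-1-(4-benzyloxy-3-methoxyphenyl)-1,3-dihydroxypropan-2-yl]oxy}-3,5-dimethoxybenzoate (threo diol 7''S,8''S)
Conditions: NaBH4, THF/H2O (4:1), 0 °C to rt
Reagents that add atoms: none
Why: Reductive cleavage of an N-acyl oxazolidinone with NaBH4 in wet THF: the exocyclic imide carbonyl is far more electrophilic than the electron-rich aromatic ester, no stereocentre is touched (the descriptor at C8'' changes from R to S only through the priority rules) and 4 is recovered.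

Step 5
Reactants: 11 threo diol
Product: 13 methyl 4-{[(1R,2S)-1-(4-benzyloxy-3-methoxyphenyl)-1,3-bis(4-nitrobenzoyloxy)propan-2-yl]oxy}-3,5-dimethoxybenzoate (erythro diester), via primary mono-ester 12 (not isolated)
Conditions: 4-O2NC6H4CO2H (3 equiv), PPh3 (3 equiv), DIAD (3 equiv), THF, 0 °C to rt
Reagents that add atoms: 4-nitrobenzoic acid O=C(O)c1ccc(cc1)[N+](=O)[O-]
Why: Mitsunobu reaction: the primary C9'' alcohol should be esterified first to 12, and the benzylic C7'' oxyphosphonium ion is then displaced by 4-nitrobenzoate in an SN2 process with inversion, which turns threo (7''S,8''S) into erythro (7''R,8''S) as known for beta-O-4 model alcohols.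

Step 6
Reactants: 13 erythro diester
Product: 14 methyl 4-{[(1R,2S)-1-(4-benzyloxy-3-methoxyphenyl)-1,3-dihydroxypropan-2-yl]oxy}-3,5-dimethoxybenzoate (erythro diol 7''R,8''S)
Conditions: K2CO3 (0.2 equiv), MeOH/THF, 0 °C to rt
Reagents that add atoms: none
Why: Base-catalysed transesterification (Zemplén-type methanolysis): the activated 4-nitrobenzoates are cleaved at the acyl carbon so that both C–O stereocentres are kept, and exchange at the methyl benzoate is degenerate.

Step 7
Reactants: 14 erythro diol
Product: 15 methyl 4-{[(4R,5S)-4-(4-benzyloxy-3-methoxyphenyl)-2,2-dimethyl-1,3-dioxan-5-yl]oxy}-3,5-dimethoxybenzoate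
Conditions: Me2C(OMe)2, PPTS (cat.), CH2Cl2, rt
Reagents that add atoms: 2,2-dimethoxypropane COC(C)(C)OC
Why: Acetal exchange (acetonide formation): the 1,3-diol should close to the six-membered 1,3-dioxane under mild acid that does not ionise the benzylic C7''–O bond, which masks both hydroxyl groups for the organometallic steps.

Step 8
Reactants: 15 acetonide ester
Product: 16 4-{[(4R,5S)-4-(4-benzyloxy-3-methoxyphenyl)-2,2-dimethyl-1,3-dioxan-5-yl]oxy}-3,5-dimethoxybenzoic acid
Conditions: LiOH (3 equiv), THF/MeOH/H2O, 40 °C; then cold 0.5 M HCl to pH 4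
Reagents that add atoms: lithium hydroxide [Li+].[OH-]
Why: Saponification (BAc2 ester hydrolysis): hydroxide cleaves the only ester left, and the acetal, benzyl ether and aryl ether groups are inert to base.

Step 9
Reactants: 17 3,5-bis(benzyloxy)phenol
Product: 18 3,5-bis(benzyloxy)-2-bromophenol
Conditions: NBS (1.0 equiv), i-Pr2NH (10 mol %), CH2Cl2, −78 to 0 °C
Reagents that add atoms: N-bromosuccinimide O=C1CCC(=O)N1Br
Why: Amine-catalysed ortho-selective electrophilic bromination of a phenol: the N-bromoamine formed in situ is guided by the phenolic OH to the equivalent C2/C6 positions, while C4 is shielded by two benzyloxy groups.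

Step 10
Reactants: 16 ring B acid; 18 ring A bromophenol
Product: 20 3,5-bis(benzyloxy)-2-bromophenyl 4-{[(4R,5S)-4-(4-benzyloxy-3-methoxyphenyl)-2,2-dimethyl-1,3-dioxan-5-yl]oxy}-3,5-dimethoxybenzoate, via O-acylisourea 19 (not isolated)
Conditions: diisopropylcarbodiimide, DMAP (10 mol %), CH2Cl2, 0 °C to rt
Reagents that add atoms: diisopropylcarbodiimide CC(C)N=C=NC(C)C (its atoms stay only in 19)
Why: Steglich esterification: the carbodiimide activates 16 as O-acylisourea 19 and DMAP relays the acyl group to the hindered phenol 18 under neutral conditions that keep the acetonide.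

Step 11
Reactants: 20 aryl ester
Product: 21 1-[3,5-bis(benzyloxy)-2-bromophenoxy]-1-(4-{[(4R,5S)-4-(4-benzyloxy-3-methoxyphenyl)-2,2-dimethyl-1,3-dioxan-5-yl]oxy}-3,5-dimethoxyphenyl)ethene
Conditions: Cp2TiMe2 (3 equiv), toluene, 70 °C, dark; filtration through basic alumina
Reagents that add atoms: dimethyltitanocene [CH3-].[CH3-].[CH-]1C=CC=C1.[CH-]1C=CC=C1.[Ti+4]
Why: Petasis methylenation: Cp2Ti=CH2 released on heating undergoes [2+2] cycloaddition with the ester carbonyl and cycloreversion to the enol ether, a conversion well known for aryl benzoates, and the non-acidic reagent tolerates aryl bromide, acetal and benzyl ethers.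

Step 12
Reactants: 21 bromo enol ether
Product: 24 2,4-bis(benzyloxy)-6-{[1-(4-{[(4R,5S)-4-(4-benzyloxy-3-methoxyphenyl)-2,2-dimethyl-1,3-dioxan-5-yl]oxy}-3,5-dimethoxyphenyl)ethenyl]oxy}benzaldehyde, via aryllithium 22 (not isolated), via lithium hemiaminal alkoxide 23 (not isolated)
Conditions: n-BuLi (1.1 equiv), THF, −78 °C; DMF, −78 to 0 °C; H2O
Reagents that add atoms: N,N-dimethylformamide CN(C)C=O; n-butyllithium [Li]CCCC (lithium stays only in 22 and 23)
Why: Bromine–lithium exchange followed by formylation with DMF (Bouveault-type aldehyde synthesis): exchange at the bromide flanked by two oxygen substituents is much faster at −78 °C than any deprotonation, and the basic aqueous quench spares the acid-labile enol ether.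

Step 13
Reactants: 24 ortho-formyl aryl 1-arylvinyl ether
Product: 25 (2S)-5,7-bis(benzyloxy)-2-(4-{[(4R,5S)-4-(4-benzyloxy-3-methoxyphenyl)-2,2-dimethyl-1,3-dioxan-5-yl]oxy}-3,5-dimethoxyphenyl)chroman-4-one
Conditions: [Rh(cod)Cl]2 (2.5 mol %), DTBM-SEGPHOS (5.5 mol %, the antipode that furnishes the 2S configuration), NaB[3,5-(CF3)2C6H3]4 (6 mol %), dry 1,4-dioxane, 80 °C
Reagents that add atoms: none
Why: Proposed new method: a cationic complex of monovalent rhodium inserts into the formyl C–H bond of 24 to give an acyl hydride of trivalent rhodium that is held by the C2=C3 alkene and by the ether oxygen at C5, the hydride then migrates to the oxygen-bearing and therefore electrophilic C2 while rhodium takes the free C3 methylene, and reductive elimination from the seven-membered rhodacycle forms the C3–C4 bond. The closest known reaction types are the enantioselective endo hydroacylation of ortho-allylbenzaldehydes with a 1,1-disubstituted alkene to 3-substituted tetralones and the hydroacylation of N-(1-substituted vinyl)indole-2-carbaldehydes, which show six-ring closure and a heteroatom on the internal alkene carbon separately, whereas an aryl 1-arylvinyl ether has not been used. Ring C closes in a formal 6-endo-trig mode. C2 is the only new stereocentre and is set in the hydride insertion by the chiral pocket of DTBM-SEGPHOS, since the side-chain stereocentres lie six bonds away across ring B and should not interfere. The step needs regioselectivity against the 2-aryl-2-methylbenzofuran-3-one, secured by the 1,1-disubstitution because the other insertion would place rhodium on a fully substituted carbon, and chemoselectivity against decarbonylation and alkene migration, secured by the two-point binding of the acyl hydride and by the absence of allylic hydrogen atoms on C2=C3. No atom is lost, the C4 ketone appears at its final oxidation level, and the precursor is acyclic and free of stereocentres in this region.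

Step 14
Reactants: 25 protected flavanone
Product: 26 (2S)-5,7-bis(benzyloxy)-2-(4-{[(1R,2S)-1-(4-benzyloxy-3-methoxyphenyl)-1,3-dihydroxypropan-2-yl]oxy}-3,5-dimethoxyphenyl)chroman-4-one
Conditions: AcOH/THF/H2O (4:1:1), 40 °C
Reagents that add atoms: none
Why: Acid-catalysed acetal hydrolysis: cleavage runs through the acetone-derived oxocarbenium ion and not through the C7''–O bond, so that 7''R is kept while the guaiacyl phenol is still benzylated, and C2 of the flavanone is stable to weak acid.

Step 15
Reactants: 26 tribenzyl ether diol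
Product: 27 (2S)-5,7-dihydroxy-2-(4-{[(1R,2S)-1,3-dihydroxy-1-(4-hydroxy-3-methoxyphenyl)propan-2-yl]oxy}-3,5-dimethoxyphenyl)chroman-4-one (target CNP0318401.1)
Conditions: H2 (1 atm), 10% Pd/C, EtOAc/MeOH, rt
Reagents that add atoms: none
Why: Catalytic hydrogenolysis of aryl benzyl ethers: the three PhCH2–OAr bonds should be cleaved faster than the secondary benzylic C7''–OH and C2–O1 bonds, and the neutral medium avoids the base-induced opening of ring C that would racemise C2.

## Compound list

1 | methyl syringate | COC(=O)c1cc(OC)c(O)c(OC)c1 | starting material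
2 | bromoacetic acid | OC(=O)CBr | starting material
3 | 2-[2,6-dimethoxy-4-(methoxycarbonyl)phenoxy]acetic acid | COC(=O)c1cc(OC)c(OCC(=O)O)c(OC)c1 | intermediate
4 | (R)-4-benzyl-1,3-oxazolidin-2-one | O=C1N[C@H](Cc2ccccc2)CO1 | starting material
5 | mixed pivalic anhydride of 3 (not isolated) | COC(=O)c1cc(OC)c(OCC(=O)OC(=O)C(C)(C)C)c(OC)c1 | intermediate
6 | (4R)-aryloxyacetyl imide | COC(=O)c1cc(OC)c(OCC(=O)N2C(=O)OC[C@H]2Cc2ccccc2)c(OC)c1 | intermediate
7 | 4-(benzyloxy)-3-methoxybenzaldehyde | COc1cc(C=O)ccc1OCc1ccccc1 | starting material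
8 | (Z)-dibutylboron enolate of 6 (not isolated) | CCCCB(CCCC)O/C(N1C(=O)OC[C@H]1Cc1ccccc1)=C\Oc1c(OC)cc(C(=O)OC)cc1OC | intermediate
9 | dibutylboron aldolate (not isolated) | COC(=O)c1cc(OC)c(O[C@@H](C(=O)N2C(=O)OC[C@H]2Cc2ccccc2)[C@@H](OB(CCCC)CCCC)c2ccc(OCc3ccccc3)c(OC)c2)c(OC)c1 | intermediate
10 | syn aldol adduct (acyl chain 2R,3S) | COC(=O)c1cc(OC)c(O[C@@H](C(=O)N2C(=O)OC[C@H]2Cc2ccccc2)[C@@H](O)c2ccc(OCc3ccccc3)c(OC)c2)c(OC)c1 | intermediate
11 | threo diol (7''S,8''S) | COC(=O)c1cc(OC)c(O[C@@H](CO)[C@@H](O)c2ccc(OCc3ccccc3)c(OC)c2)c(OC)c1 | intermediate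
12 | C9'' mono-4-nitrobenzoate (7''S,8''S, not isolated) | COC(=O)c1cc(OC)c(O[C@@H](COC(=O)c2ccc(cc2)[N+](=O)[O-])[C@@H](O)c2ccc(OCc3ccccc3)c(OC)c2)c(OC)c1 | intermediate
13 | erythro bis(4-nitrobenzoate) (7''R,8''S) | COC(=O)c1cc(OC)c(O[C@@H](COC(=O)c2ccc(cc2)[N+](=O)[O-])[C@H](OC(=O)c2ccc(cc2)[N+](=O)[O-])c2ccc(OCc3ccccc3)c(OC)c2)c(OC)c1 | intermediate
14 | erythro diol (7''R,8''S) | COC(=O)c1cc(OC)c(O[C@@H](CO)[C@H](O)c2ccc(OCc3ccccc3)c(OC)c2)c(OC)c1 | intermediate
15 | (4R,5S)-acetonide methyl ester | COC(=O)c1cc(OC)c(O[C@H]2COC(C)(C)O[C@@H]2c2ccc(OCc3ccccc3)c(OC)c2)c(OC)c1 | intermediate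
16 | (4R,5S)-acetonide benzoic acid | OC(=O)c1cc(OC)c(O[C@H]2COC(C)(C)O[C@@H]2c2ccc(OCc3ccccc3)c(OC)c2)c(OC)c1 | intermediate
17 | 3,5-bis(benzyloxy)phenol | Oc1cc(OCc2ccccc2)cc(OCc2ccccc2)c1 | starting material
18 | 3,5-bis(benzyloxy)-2-bromophenol | Oc1cc(OCc2ccccc2)cc(OCc2ccccc2)c1Br | intermediate
19 | O-acylisourea of 16 (not isolated) | CC(C)NC(=NC(C)C)OC(=O)c1cc(OC)c(O[C@H]2COC(C)(C)O[C@@H]2c2ccc(OCc3ccccc3)c(OC)c2)c(OC)c1 | intermediate
20 | aryl ester | O=C(Oc1cc(OCc2ccccc2)cc(OCc2ccccc2)c1Br)c1cc(OC)c(O[C@H]2COC(C)(C)O[C@@H]2c2ccc(OCc3ccccc3)c(OC)c2)c(OC)c1 | intermediate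
21 | bromoaryl 1-arylvinyl ether | C=C(Oc1cc(OCc2ccccc2)cc(OCc2ccccc2)c1Br)c1cc(OC)c(O[C@H]2COC(C)(C)O[C@@H]2c2ccc(OCc3ccccc3)c(OC)c2)c(OC)c1 | intermediate
22 | aryllithium (not isolated) | C=C(Oc1cc(OCc2ccccc2)cc(OCc2ccccc2)c1[Li])c1cc(OC)c(O[C@H]2COC(C)(C)O[C@@H]2c2ccc(OCc3ccccc3)c(OC)c2)c(OC)c1 | intermediate
23 | lithium hemiaminal alkoxide (not isolated) | C=C(Oc1cc(OCc2ccccc2)cc(OCc2ccccc2)c1C([O-])N(C)C)c1cc(OC)c(O[C@H]2COC(C)(C)O[C@@H]2c2ccc(OCc3ccccc3)c(OC)c2)c(OC)c1.[Li+] | intermediate
24 | ortho-formyl aryl 1-arylvinyl ether | C=C(Oc1cc(OCc2ccccc2)cc(OCc2ccccc2)c1C=O)c1cc(OC)c(O[C@H]2COC(C)(C)O[C@@H]2c2ccc(OCc3ccccc3)c(OC)c2)c(OC)c1 | intermediate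
25 | protected (2S)-flavanone | O=C1C[C@@H](c2cc(OC)c(O[C@H]3COC(C)(C)O[C@@H]3c3ccc(OCc4ccccc4)c(OC)c3)c(OC)c2)Oc2cc(OCc3ccccc3)cc(OCc3ccccc3)c12 | intermediate
26 | (2S,7''R,8''S)-tribenzyl ether diol | O=C1C[C@@H](c2cc(OC)c(O[C@@H](CO)[C@H](O)c3ccc(OCc4ccccc4)c(OC)c3)c(OC)c2)Oc2cc(OCc3ccccc3)cc(OCc3ccccc3)c12 | intermediate
27 | CNP0318401.1 (2S,7''R,8''S) | COc1cc([C@@H](O)[C@H](CO)Oc2c(OC)cc([C@@H]3CC(=O)c4c(O)cc(O)cc4O3)cc2OC)ccc1O | target

## Step count and risks

Total step count: 15. Longest linear sequence: 14 steps (steps 1–8 and 10–15, from methyl syringate); step 9 runs in parallel.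

**Step 13 (hydroacylation).**
- What may go wrong: decarbonylation of the acyl rhodium hydride, Lewis-acid-type aldol closure or hydrolysis of the enol ether by the cationic metal, or poor facial selectivity in the hydride insertion.
- The fallback sets out from 24 and comes back at 25, and it forms the same C3–C4 bond by known radical chemistry. A thiol-catalysed radical-chain acyl cyclisation of an alkenal is used (tert-dodecanethiol, 1,1'-azobis(cyclohexanecarbonitrile), toluene, 100 °C).
- The aroyl radical should add 6-endo to the C3 methylene, because this gives the benzylic, oxygen-stabilised C2 radical. Hydrogen transfer from the thiol to that radical is not face-selective.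
- The closure therefore gives 25 together with the 2R epimer F1. The two are diastereomers and would be separated by chromatography.
- F1 would be recycled with catalytic DBU through the 2'-hydroxychalcone F2 and reclosure, followed by a new separation.

**Step 5 (double Mitsunobu).**
- What may go wrong: ionisation of the activated electron-rich benzylic alcohol with loss of stereochemical fidelity, or elimination across C7''–C8''.
- The fallback sets out from 11 and comes back at 14, replacing substitution by an oxidation and reduction pair.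
- Selective benzylic oxidation with DDQ (1,4-dioxane, rt) should give the aryl ketone F3 with C8'' untouched.
- Noyori-type asymmetric transfer hydrogenation with RuCl[(S,S)-TsDPEN](p-cymene) in HCO2H/Et3N should then set 7''R under catalyst control. The weakly acidic medium limits epimerisation at C8''. Step 6 is no longer needed.

**Step 11 (methylenation).**
- What may go wrong: sluggish attack on the hindered ortho-bromoaryl ester, competing acyl–oxygen cleavage, and hydrolysis of the enol ether during isolation.
- The fallback sets out from 16 and comes back at 24, bypassing steps 10–12. It forms the O1–C2 bond by cross-coupling instead of carbonyl olefination.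
- MeLi (2.2 equiv, THF, −78 to 0 °C) should convert the acid into the methyl ketone F4.
- KN(SiMe3)2 and PhNTf2 should then give the 1-arylvinyl triflate F5.
- Coupling catalysed by zerovalent palladium (Pd2(dba)3, 2-(di-tert-butylphosphino)biphenyl, K3PO4, toluene, 80 °C) with 2,4-bis(benzyloxy)-6-hydroxybenzaldehyde F6 should deliver 24 with the formyl group already in place.
- F6 is made from 2,4,6-trihydroxybenzaldehyde with BnBr and K2CO3, the chelated ortho hydroxyl staying free.

Further compounds
F1 | step 13 | (2R)-epimer of protected flavanone 25 | O=C1C[C@H](c2cc(OC)c(O[C@H]3COC(C)(C)O[C@@H]3c3ccc(OCc4ccccc4)c(OC)c3)c(OC)c2)Oc2cc(OCc3ccccc3)cc(OCc3ccccc3)c12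
F2 | step 13 | (E)-2'-hydroxy-4',6'-bis(benzyloxy)chalcone with the protected side chain | O=C(/C=C/c1cc(OC)c(O[C@H]2COC(C)(C)O[C@@H]2c2ccc(OCc3ccccc3)c(OC)c2)c(OC)c1)c1c(O)cc(OCc2ccccc2)cc1OCc1ccccc1
F3 | step 5 | methyl 4-{[(2S)-1-(4-benzyloxy-3-methoxyphenyl)-3-hydroxy-1-oxopropan-2-yl]oxy}-3,5-dimethoxybenzoate | COC(=O)c1cc(OC)c(O[C@@H](CO)C(=O)c2ccc(OCc3ccccc3)c(OC)c2)c(OC)c1
F4 | step 11 | ring B methyl ketone with the (4R,5S)-acetonide side chain | CC(=O)c1cc(OC)c(O[C@H]2COC(C)(C)O[C@@H]2c2ccc(OCc3ccccc3)c(OC)c2)c(OC)c1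
F5 | step 11 | 1-arylvinyl triflate of F4 | C=C(OS(=O)(=O)C(F)(F)F)c1cc(OC)c(O[C@H]2COC(C)(C)O[C@@H]2c2ccc(OCc3ccccc3)c(OC)c2)c(OC)c1
F6 | step 11 | 2,4-bis(benzyloxy)-6-hydroxybenzaldehyde | O=Cc1c(O)cc(OCc2ccccc2)cc1OCc1ccccc1
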